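**Retrosynthetic overview**
1. Sophonorol D (14) comes from its 5,7-bis-TIPS ether 13 by fluoride desilylation (last step).
2. 13 comes from racemic 3-hydroxychromanone 11 and quinone monoketal 7 by an organocatalytic asymmetric conjugate addition/aromatisation. This one operation forms the C3–C1' bond and the C3 stereocentre and unveils the 2'-OMe/5'-OH pattern of ring B.
3. 11 comes from 5,7-dihydroxychroman-4-one 8 (silylation, enolate hydroxylation). 7 comes from 2,4-dimethoxyphenol 1 (silylation, ortho-lithiation/prenylation, PhI(OAc)2/MeOH).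
4. Ring order: rings A and C are bought together as the chromanone, ring B is carried as a dearomatised dienone and becomes aromatic in the key step; no ring is closed in the route.

Assumption: 1, 3 and 8 are taken as catalogue chemicals, and the facial sense of the new step is to be established on the first run.

**Route**

Step 1
Reactants: 1 2,4-dimethoxyphenol
Product: 2 (2,4-dimethoxyphenoxy)triisopropylsilane
Conditions: TIPSCl, imidazole, DMF, 23 °C
Reagents that add atoms: triisopropylsilyl chloride (TIPSCl), CC(C)[Si](Cl)(C(C)C)C(C)C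
Why: Routine silyl ether formation on a phenol; the bulky TIPS group resists n-BuLi, does not direct metalation and shields C6, so the next lithiation is governed by the two methoxy groups.

Step 2
Reactants: 2 (2,4-dimethoxyphenoxy)triisopropylsilane; 3 prenyl bromide (1-bromo-3-methylbut-2-ene)
Product: 6 2,4-dimethoxy-3-(3-methylbut-2-en-1-yl)phenol, via aryllithium 4 (not isolated), via prenylated silyl ether 5 (not isolated)
Conditions: n-BuLi, TMEDA, THF, 0 → 23 °C; CuBr·SMe2 (10 mol %), 3, −40 → 0 °C; then TBAF, 23 °C; AcOH quench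
Reagents that add atoms: none
Why: Directed ortho-metalation at the carbon flanked by both methoxy groups (the site at which 1,2,4-trimethoxybenzene lithiates), copper-assisted SN2 allylation with prenyl bromide and in-flask fluoride desilylation give the phenol.

Step 3
Reactants: 6 2,4-dimethoxy-3-(3-methylbut-2-en-1-yl)phenol
Product: 7 2,4,4-trimethoxy-3-(3-methylbut-2-en-1-yl)cyclohexa-2,5-dien-1-one
Conditions: PhI(OAc)2, MeOH, 0 °C
Reagents that add atoms: methanol, CO
Why: Hypervalent-iodine oxidative dearomatisation of a para-methoxyphenol, in which methanol traps the phenoxenium ion at the methoxy-bearing para carbon to give the para-quinone monoketal; the prenyl alkene is inert to PhI(OAc)2 without acid activation.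

Step 4
Reactants: 8 5,7-dihydroxychroman-4-one
Product: 9 5,7-bis(triisopropylsilyloxy)chroman-4-one
Conditions: TIPSOTf, 2,6-lutidine, CH2Cl2, 0 → 23 °C
Reagents that add atoms: triisopropylsilyl trifluoromethanesulfonate (TIPSOTf), CC(C)[Si](OS(=O)(=O)C(F)(F)F)(C(C)C)C(C)C
Why: The silyl triflate silylates the hydrogen-bonded 5-OH as well as the 7-OH; the TIPS ethers mask the acidic phenols and the nucleophilic phloroglucinol ring for the base-catalysed key step and come off later with fluoride, without acid.

Step 5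
Reactants: 9 5,7-bis(triisopropylsilyloxy)chroman-4-one
Product: 11 rac-3-hydroxy-5,7-bis(triisopropylsilyloxy)chroman-4-one, via potassium enolate 10 (not isolated)
Conditions: KN(SiMe3)2, THF, −78 °C; 2-(phenylsulfonyl)-3-phenyloxaziridine, −78 °C; AcOH quench
Reagents that add atoms: 2-(phenylsulfonyl)-3-phenyloxaziridine (Davis oxaziridine), O=S(=O)(N1OC1c1ccccc1)c1ccccc1
Why: Davis α-hydroxylation of the potassium enolate (electrophilic oxygen transfer from the N-sulfonyloxaziridine) gives the secondary ketol; it is left racemic on purpose because this centre is flattened again in step 6.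

Step 6
Reactants: 11 rac-3-hydroxy-5,7-bis(triisopropylsilyloxy)chroman-4-one; 7 2,4,4-trimethoxy-3-(3-methylbut-2-en-1-yl)cyclohexa-2,5-dien-1-one
Product: 13 (3S)-3-hydroxy-3-[5-hydroxy-2,4-dimethoxy-3-(3-methylbut-2-en-1-yl)phenyl]-5,7-bis(triisopropylsilyloxy)chroman-4-one, via Michael adduct 12 (not isolated)
Conditions: bifunctional iminophosphorane–thiourea organocatalyst 1-[3,5-bis(trifluoromethyl)phenyl]-3-(3,3-dimethyl-1-{[tris(4-methoxyphenyl)-λ5-phosphanylidene]amino}butan-2-yl)thiourea (10 mol %, enantiomer that gives the (3S) product), toluene, −30 °C, Ar; then TsOH·H2O (30 mol %), CH2Cl2, 0 °C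
Reagents that add atoms: none
Why: Proposed new method: enantioselective α-arylation of a cyclic α-hydroxy aryl ketone by a para-quinone monoketal under bifunctional Brønsted-base/hydrogen-bond-donor organocatalysis — the iminophosphorane removes the C3–H of 11 (activated by the aryl ketone, the α-OH and the β-aryloxy group) to give an achiral hydrogen-bonded enediolate, which erases the racemic centre; the thiourea/iminophosphonium N–H array holds the enediolate oxygens and the dienone carbonyl of 7 and steers conjugate addition of C3 through its Re face (giving 3S) to the only unsubstituted β-carbon of 7; acid then ionises the push–pull-stabilised ketal of 12, and loss of MeOH with tautomerisation restores aromatic ring B with 2'-OMe and 5'-OH in place; the closest known reaction types are the base- or phase-transfer-catalysed enantioselective α-arylation of β-keto esters and oxindoles with quinones and the Michael addition/aromatisation of stabilised carbanions with quinone monoketals.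

Step 7
Reactants: 13 (3S)-3-hydroxy-3-[5-hydroxy-2,4-dimethoxy-3-(3-methylbut-2-en-1-yl)phenyl]-5,7-bis(triisopropylsilyloxy)chroman-4-one
Product: 14 sophonorol D, (3S)-3,5,7-trihydroxy-3-[5-hydroxy-2,4-dimethoxy-3-(3-methylbut-2-en-1-yl)phenyl]chroman-4-one
Conditions: TBAF, AcOH, THF, 0 °C
Reagents that add atoms: none
Why: Buffered fluoride cleavage of the two aryl silyl ethers (desilylation) frees the 5- and 7-OH without acid or strong base, so the prenyl group and the quaternary α-ketol (no α-hydrogen, so no epimerisation) are untouched.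

**Compound list**
1 | 2,4-dimethoxyphenol | COc1ccc(O)c(OC)c1 | starting material
2 | (2,4-dimethoxyphenoxy)triisopropylsilane | COc1ccc(O[Si](C(C)C)(C(C)C)C(C)C)c(OC)c1 | intermediate
3 | prenyl bromide (1-bromo-3-methylbut-2-ene) | CC(C)=CCBr | starting material
4 | [2,6-dimethoxy-3-(triisopropylsilyloxy)phenyl]lithium | [Li]c1c(OC)ccc(O[Si](C(C)C)(C(C)C)C(C)C)c1OC | intermediate
5 | [2,4-dimethoxy-3-(3-methylbut-2-en-1-yl)phenoxy]triisopropylsilane | COc1ccc(O[Si](C(C)C)(C(C)C)C(C)C)c(OC)c1CC=C(C)C | intermediate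
6 | 2,4-dimethoxy-3-(3-methylbut-2-en-1-yl)phenol | COc1ccc(O)c(OC)c1CC=C(C)C | intermediate
7 | 2,4,4-trimethoxy-3-(3-methylbut-2-en-1-yl)cyclohexa-2,5-dien-1-one | COC1=C(CC=C(C)C)C(OC)(OC)C=CC1=O | intermediate
8 | 5,7-dihydroxychroman-4-one | O=C1CCOc2cc(O)cc(O)c12 | starting material
9 | 5,7-bis(triisopropylsilyloxy)chroman-4-one | O=C1CCOc2cc(O[Si](C(C)C)(C(C)C)C(C)C)cc(O[Si](C(C)C)(C(C)C)C(C)C)c12 | intermediate
10 | potassium 5,7-bis(triisopropylsilyloxy)-2H-chromen-4-olate | [K+].[O-]C1=CCOc2cc(O[Si](C(C)C)(C(C)C)C(C)C)cc(O[Si](C(C)C)(C(C)C)C(C)C)c12 | intermediate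
11 | rac-3-hydroxy-5,7-bis(triisopropylsilyloxy)chroman-4-one (racemic at C3) | O=C1C(O)COc2cc(O[Si](C(C)C)(C(C)C)C(C)C)cc(O[Si](C(C)C)(C(C)C)C(C)C)c12 | intermediate
12 | (3S)-3-hydroxy-3-[2,2,4-trimethoxy-3-(3-methylbut-2-en-1-yl)-5-oxocyclohex-3-en-1-yl]-5,7-bis(triisopropylsilyloxy)chroman-4-one (both epimers at the cyclohexene carbon) | COC1=C(CC=C(C)C)C(OC)(OC)C(CC1=O)[C@]2(O)COc3cc(O[Si](C(C)C)(C(C)C)C(C)C)cc(O[Si](C(C)C)(C(C)C)C(C)C)c3C2=O | intermediate
13 | (3S)-3-hydroxy-3-[5-hydroxy-2,4-dimethoxy-3-(3-methylbut-2-en-1-yl)phenyl]-5,7-bis(triisopropylsilyloxy)chroman-4-one | COc1c(O)cc([C@]2(O)COc3cc(O[Si](C(C)C)(C(C)C)C(C)C)cc(O[Si](C(C)C)(C(C)C)C(C)C)c3C2=O)c(OC)c1CC=C(C)C | intermediate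
14 | sophonorol D, (3S)-3,5,7-trihydroxy-3-[5-hydroxy-2,4-dimethoxy-3-(3-methylbut-2-en-1-yl)phenyl]chroman-4-one | COc1c(O)cc([C@]2(O)COc3cc(O)cc(O)c3C2=O)c(OC)c1CC=C(C)C | target

**Step count and risks**
Total steps: 7. Longest linear sequence: 5 (steps 1, 2, 3, 6, 7, from 2,4-dimethoxyphenol); the ring A/C branch is steps 4 and 5.

The step most likely to fail is step 6, the proposed new α-arylation. The enediolate of 11 may be formed too slowly, may reduce the dienone (giving the 3-hydroxychromone), may open ring C by β-elimination of the aryloxide, or may add with low facial selectivity. The ee is measured on 13 by chiral HPLC and the configuration checked by ECD against the natural product. The fallback uses known chemistry only, sets out from 5 (isolated by leaving out the TBAF treatment in step 2) and 9, and comes back to the route at 14. Compound 5 is brominated with NBS (MeCN, −20 °C, dark) at the ring position para to the 2-methoxy group to give [5-bromo-2,4-dimethoxy-3-(3-methylbut-2-en-1-yl)phenoxy]triisopropylsilane F1. Palladium-catalysed ketone α-arylation of 9 with F1 (Pd(OAc)2, P(t-Bu)3·HBF4, NaOt-Bu, toluene, 60 °C) gives racemic 3-[2,4-dimethoxy-3-(3-methylbut-2-en-1-yl)-5-(triisopropylsilyloxy)phenyl]-5,7-bis(triisopropylsilyloxy)chroman-4-one F2. Enantioselective aerobic α-hydroxylation of F2 under chiral phase-transfer catalysis (cinchona-derived quaternary ammonium salt 5 mol %, O2, P(OEt)3, Cs2CO3, toluene, 0 °C) gives (3S)-3-[2,4-dimethoxy-3-(3-methylbut-2-en-1-yl)-5-(triisopropylsilyloxy)phenyl]-3-hydroxy-5,7-bis(triisopropylsilyloxy)chroman-4-one F3. TBAF/AcOH as in step 7 then removes all three silyl groups to give 14.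

Second is step 5, the enolate hydroxylation. The chromanone enolate can open by β-elimination, can add to the sulfonimine by-product, or the ketol 11 can be over-oxidised or air-oxidised on isolation. The fallback sets out from 9 and comes back at 11 by a Rubottom sequence that avoids a free enolate. TMSOTf/Et3N (CH2Cl2, 0 °C) gives the silyl enol ether 5,7-bis(triisopropylsilyloxy)-4-(trimethylsilyloxy)-2H-chromene F4. Dimethyldioxirane (acetone, −40 °C) gives the silyloxy epoxide 3,4-epoxy-4-(trimethylsilyloxy)-5,7-bis(triisopropylsilyloxy)chromane F5, which rearranges by silyl shift to 3-(trimethylsilyloxy)-5,7-bis(triisopropylsilyloxy)chroman-4-one F6. Aqueous citric acid/THF cleaves the trimethylsilyl ether to give 11.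

Third is step 2. The lithiation site is taken as secure, but the hindered aryllithium 4 may alkylate sluggishly or give some of the SN2' (1,1-dimethylallyl) isomer. The fallback sets out from 2 and comes back at 5, which is then desilylated to 6 with TBAF as in step 2; it builds the prenyl group by olefin metathesis. Compound 2 is lithiated as before and trapped with allyl bromide to give (3-allyl-2,4-dimethoxyphenoxy)triisopropylsilane F7. Cross-metathesis of F7 with 2-methylbut-2-ene (second-generation Grubbs catalyst RuCl2(=CHPh)(PCy3)(H2IMes), CH2Cl2, 40 °C) gives 5.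

**Further compounds**
F1 | step 6 | [5-bromo-2,4-dimethoxy-3-(3-methylbut-2-en-1-yl)phenoxy]triisopropylsilane | COc1c(Br)cc(O[Si](C(C)C)(C(C)C)C(C)C)c(OC)c1CC=C(C)C
F2 | step 6 | rac-3-[2,4-dimethoxy-3-(3-methylbut-2-en-1-yl)-5-(triisopropylsilyloxy)phenyl]-5,7-bis(triisopropylsilyloxy)chroman-4-one | COc1c(O[Si](C(C)C)(C(C)C)C(C)C)cc(C2COc3cc(O[Si](C(C)C)(C(C)C)C(C)C)cc(O[Si](C(C)C)(C(C)C)C(C)C)c3C2=O)c(OC)c1CC=C(C)C
F3 | step 6 | (3S)-3-[2,4-dimethoxy-3-(3-methylbut-2-en-1-yl)-5-(triisopropylsilyloxy)phenyl]-3-hydroxy-5,7-bis(triisopropylsilyloxy)chroman-4-one | COc1c(O[Si](C(C)C)(C(C)C)C(C)C)cc([C@]2(O)COc3cc(O[Si](C(C)C)(C(C)C)C(C)C)cc(O[Si](C(C)C)(C(C)C)C(C)C)c3C2=O)c(OC)c1CC=C(C)C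
F4 | step 5 | 5,7-bis(triisopropylsilyloxy)-4-(trimethylsilyloxy)-2H-chromene | C[Si](C)(C)OC1=CCOc2cc(O[Si](C(C)C)(C(C)C)C(C)C)cc(O[Si](C(C)C)(C(C)C)C(C)C)c12
F5 | step 5 | rac-3,4-epoxy-4-(trimethylsilyloxy)-5,7-bis(triisopropylsilyloxy)chromane | C[Si](C)(C)OC12OC1COc1cc(O[Si](C(C)C)(C(C)C)C(C)C)cc(O[Si](C(C)C)(C(C)C)C(C)C)c12
F6 | step 5 | rac-3-(trimethylsilyloxy)-5,7-bis(triisopropylsilyloxy)chroman-4-one | C[Si](C)(C)OC1COc2cc(O[Si](C(C)C)(C(C)C)C(C)C)cc(O[Si](C(C)C)(C(C)C)C(C)C)c2C1=O
F7 | step 2 | (3-allyl-2,4-dimethoxyphenoxy)triisopropylsilane | COc1ccc(O[Si](C(C)C)(C(C)C)C(C)C)c(OC)c1CC=C
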